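Ring B (B1 bridging CH2, B2 OH, B3 butanoyl, B4 OH, B5 Me, B6 OMe) is cut across B1–B2 and B3–B4. The feature exploited: B6 carries the only methoxy, so B4–B5–B6–B1 is the carbon chain of a 1,3-dimethoxy-1-silyloxydiene, and B2–B3 come from the triple bond of a 1-alkoxyhex-1-yn-3-one. One cycloaddition–aromatisation closes ring B and sets all six substituents, the benzylic link to ring A included. The precursor is a silyl ketene acetal diene whose terminal carbon bears the CH2 of tribenzylated ring A, with one ring A carbon left free for the later pentanoyl group; its partner is an isopropoxy ynone.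

Key step: step 8

Remarks on the chemistry (made before the steps):
- Ring A is the pentanoyl ring. Going round it: the pentanoyl-bearing carbon, C–OH, C–Me, C–OH, the carbon bearing the bridging CH2, C–OH. The target has no stereocentre.
- Ring A is attached by aldol addition and ionic deoxygenation. A 2,4,6-trialkoxybenzyl halide ionises and self-condenses too readily to serve as an alkylating agent.
- The ynone carries an isopropyl ether, not a primary alkyl ether. Once B4–OH chelates the butanoyl carbonyl, a second ortho ether is no longer cleaved by chelation, and a primary ether at B2 would compete poorly with the twisted B6 methoxy. A secondary ether is cleaved by BCl3 at low temperature while methyl ethers survive.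
- Assumption: N-methoxy-N-methylbutanamide (14) is taken as a catalogue compound; otherwise it is one amidation from butanoyl chloride.

Step 1
Reactants: 1 2,4,6-trihydroxytoluene
Product: 3 2,4,6-trihydroxy-3-methylbenzaldehyde, via aryl iminium chloride 2 (not isolated)
Conditions: POCl3, DMF, EtOAc, 0 °C → rt; then H2O, 60 °C
Reagents that add atoms: N,N-dimethylformamide, CN(C)C=O; water, O
Why: Vilsmeier–Haack formylation, in which the phloroglucinol ring attacks the chloroiminium ion at one of its two equivalent free carbons and the iminium salt formed resists a second formylation until it is hydrolysed.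

Step 2
Reactants: 3 2,4,6-trihydroxy-3-methylbenzaldehyde
Product: 4 2,4,6-tris(benzyloxy)-3-methylbenzaldehyde
Conditions: BnBr, K2CO3, DMF, 60 °C
Reagents that add atoms: benzyl bromide, BrCc1ccccc1
Why: Williamson etherification, in which the formyl group lowers the nucleophilicity of the remaining ring carbon so that O-benzylation of the three phenoxides should prevail over C-benzylation.

Step 3
Reactants: 4 2,4,6-tris(benzyloxy)-3-methylbenzaldehyde; 5 methyl 2-methyl-3-oxobutanoate
Product: 7 methyl 5-hydroxy-2-methyl-3-oxo-5-[2,4,6-tris(benzyloxy)-3-methylphenyl]pentanoate (racemic mixture of diastereomers), via keto ester dianion 6 (not isolated)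
Conditions: 5, NaH, THF, 0 °C; n-BuLi, 0 °C; then 4, −78 → −40 °C; AcOH
Reagents that add atoms: none
Why: Aldol addition of a Huckin–Weiler β-keto ester dianion, which reacts only at its terminal carbon; the two stereocentres (C2, C5) form without control and both are erased in steps 4 and 5.

Step 4
Reactants: 7 methyl 5-hydroxy-2-methyl-3-oxo-5-[2,4,6-tris(benzyloxy)-3-methylphenyl]pentanoate
Product: 8 methyl 2-methyl-3-oxo-5-[2,4,6-tris(benzyloxy)-3-methylphenyl]pentanoate (racemic)
Conditions: Et3SiH, CF3CO2H, CH2Cl2, −20 → 0 °C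
Reagents that add atoms: none
Why: Kursanov–Parnes ionic hydrogenation, in which the trialkoxyaryl ring lets the benzylic cation form at low temperature for capture by the silane, and any enone from competing dehydration should be reduced to the same product by protonation and hydride delivery at the benzylic carbon.

Step 5
Reactants: 8 methyl 2-methyl-3-oxo-5-[2,4,6-tris(benzyloxy)-3-methylphenyl]pentanoate
Product: 10 methyl (2E)-3-methoxy-2-methyl-5-[2,4,6-tris(benzyloxy)-3-methylphenyl]pent-2-enoate, via dimethyl ketal 9 (not isolated)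
Conditions: HC(OMe)3, H2SO4 (cat.), MeOH, 50 °C; then PhMe, 90 °C
Reagents that add atoms: trimethyl orthoformate, COC(OC)OC
Why: Acid-catalysed ketalisation with the orthoester and loss of methanol (enol ether formation) should give the conjugated E enoate as the thermodynamic isomer, and any Z or deconjugated isomer gives the same dienolate in step 6.

Step 6
Reactants: 10 methyl (2E)-3-methoxy-2-methyl-5-[2,4,6-tris(benzyloxy)-3-methylphenyl]pent-2-enoate
Product: 12 (1E,3Z)-1,3-dimethoxy-2-methyl-1-trimethylsilyloxy-5-[2,4,6-tris(benzyloxy)-3-methylphenyl]penta-1,3-diene, via lithium dienolate 11 (not isolated)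
Conditions: LiN(iPr)2, THF, −78 °C; Me3SiCl, −78 → 0 °C; non-aqueous work-up, used crude
Reagents that add atoms: chlorotrimethylsilane, C[Si](C)(C)Cl
Why: Kinetic γ-deprotonation of a β-alkoxy enoate and O-silylation of the dienolate (the standard entry to Brassard-type dienes); allylic strain should place the arylmethyl group cis to the C3 methoxy (3Z), outward in the s-cis diene, and the C1 geometry drawn is of no consequence because it is lost in step 8.

Step 7
Reactants: 13 trichloroethene; 14 N-methoxy-N-methylbutanamide
Product: 17 1-(propan-2-yloxy)hex-1-yn-3-one, via dichloroenol ether 15 (not isolated), via lithium alkoxyacetylide 16 (not isolated)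
Conditions: KH, iPrOH, THF, 0 °C; 13, −50 °C → rt; n-BuLi (2.2 equiv), −78 → −40 °C; 14, −78 → −20 °C; aq. NH4Cl; rapid filtration through Et3N-deactivated silica, stored cold and used promptly
Reagents that add atoms: propan-2-ol, CC(C)O
Why: Net vinylic substitution of chloride in trichloroethene by the alkoxide gives the dichloroenol ether, n-BuLi converts it into the lithium alkoxyacetylide by elimination and Li/Cl exchange, and acylation by the N-methoxy-N-methylamide (Weinreb ketone synthesis) should stop at the ynone.

Step 8
Reactants: 12 (1E,3Z)-1,3-dimethoxy-2-methyl-1-trimethylsilyloxy-5-[2,4,6-tris(benzyloxy)-3-methylphenyl]penta-1,3-diene; 17 1-(propan-2-yloxy)hex-1-yn-3-one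
Product: 19 1-[6-hydroxy-4-methoxy-5-methyl-2-(propan-2-yloxy)-3-[[2,4,6-tris(benzyloxy)-3-methylphenyl]methyl]phenyl]butan-1-one, via cyclohexadiene adduct 18 (not isolated)
Conditions: 12, 17 (2 equiv), PhMe (1 M), rt → 45 °C; then 1 M HCl, THF, 0 °C
Reagents that add atoms: none
Why: Proposed new method: the diene terminus C4 (future B1), the most nucleophilic carbon of the silyl ketene acetal diene, should add to the alkoxy-bearing β-carbon of the ynone (B2), and the α-carbon (B3) then bonds to the ketene acetal carbon C1 (B4), either in concert as an asynchronous Diels–Alder reaction or stepwise as a vinylogous Mukaiyama–Michael addition followed by closure of the allenolate onto the oxocarbenium ion. The closest known reaction type is the Diels–Alder/aromatisation of 1,3-dialkoxy-1-silyloxydienes with acetylenic ketones and esters to give resorcinol ethers; a β-alkoxy ynone has not been shown as the two-carbon partner. Ring B closes as a six-membered carbocycle by (4+2) union (a 6-endo closure in the stepwise picture), and dilute acid then removes the silyl methyl ketal at B4, after which loss of the B1 hydrogen gives the arene with B4–OH. No stereocentre remains, since B1 and B4 of adduct 18 both become aromatic carbons. The regiochemistry needed (B1 to B2, B4 to B3) rests on matched polarisation: the oxygen donors make diene C4 nucleophilic, the carbonyl makes the ynone β-carbon electrophilic, and the isopropoxy group lowers the reactivity of that carbon without reversing its polarity. The temperature is kept below 50 °C so that the isopropyl ynol ether does not lose propene by retro-ene fragmentation.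

Step 9
Reactants: 19 1-[6-hydroxy-4-methoxy-5-methyl-2-(propan-2-yloxy)-3-[[2,4,6-tris(benzyloxy)-3-methylphenyl]methyl]phenyl]butan-1-one
Product: 20 1-[2,4,6-tris(benzyloxy)-3-[[3-butanoyl-4-hydroxy-6-methoxy-5-methyl-2-(propan-2-yloxy)phenyl]methyl]-5-methylphenyl]pentan-1-one
Conditions: pentanoic acid, (CF3CO)2O, CH2Cl2, 0 °C → rt; then K2CO3, MeOH, rt
Reagents that add atoms: pentanoic acid, CCCCC(=O)O
Why: Friedel–Crafts acylation by the mixed anhydride, in which the one free carbon of ring A is the only unsubstituted aromatic carbon of the molecule and is activated by two ortho and one para benzyloxy groups, while the chelated B4–OH should resist O-acylation (the basic methanol treatment returns the phenol if it does not).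

Step 10
Reactants: 20 1-[2,4,6-tris(benzyloxy)-3-[[3-butanoyl-4-hydroxy-6-methoxy-5-methyl-2-(propan-2-yloxy)phenyl]methyl]-5-methylphenyl]pentan-1-one
Product: 21 1-[3-[(3-butanoyl-2,4-dihydroxy-6-methoxy-5-methylphenyl)methyl]-2,4,6-trihydroxy-5-methylphenyl]pentan-1-one (CNP0210501.0)
Conditions: BCl3 (excess), C6HMe5, CH2Cl2, −78 → 0 °C; MeOH quench, aqueous work-up
Reagents that add atoms: none
Why: Lewis acid ether cleavage, in which BCl3 with pentamethylbenzene as cation scavenger removes the three aryl benzyl ethers at low temperature and cleaves the secondary isopropyl ether by an SN1-like path, whereas the primary methyl ether at B6, which has no ortho carbonyl to direct the boron, should survive below 0 °C.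

Compound list
1 | 2,4,6-trihydroxytoluene (2-methylbenzene-1,3,5-triol) | Cc1c(O)cc(O)cc1O | starting material
2 | [(2,4,6-trihydroxy-3-methylphenyl)methylidene]dimethylazanium chloride | C[N+](C)=Cc1c(O)c(C)c(O)cc1O.[Cl-] | intermediate (not isolated)
3 | 2,4,6-trihydroxy-3-methylbenzaldehyde | O=Cc1c(O)c(C)c(O)cc1O | intermediate
4 | 2,4,6-tris(benzyloxy)-3-methylbenzaldehyde | O=Cc1c(OCc2ccccc2)c(C)c(OCc2ccccc2)cc1OCc1ccccc1 | intermediate
5 | methyl 2-methyl-3-oxobutanoate (methyl 2-methylacetoacetate, racemic) | CC(=O)C(C)C(=O)OC | starting material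
6 | sodium lithium 1-methoxy-2-methylbuta-1,3-diene-1,3-diolate (dianion of 5) | [Na+].[Li+].C=C([O-])C(C)=C([O-])OC | intermediate (not isolated)
7 | methyl 5-hydroxy-2-methyl-3-oxo-5-[2,4,6-tris(benzyloxy)-3-methylphenyl]pentanoate (racemic mixture of diastereomers) | COC(=O)C(C)C(=O)CC(O)c1c(OCc2ccccc2)c(C)c(OCc2ccccc2)cc1OCc1ccccc1 | intermediate
8 | methyl 2-methyl-3-oxo-5-[2,4,6-tris(benzyloxy)-3-methylphenyl]pentanoate (racemic) | COC(=O)C(C)C(=O)CCc1c(OCc2ccccc2)c(C)c(OCc2ccccc2)cc1OCc1ccccc1 | intermediate
9 | methyl 3,3-dimethoxy-2-methyl-5-[2,4,6-tris(benzyloxy)-3-methylphenyl]pentanoate (racemic) | COC(=O)C(C)C(OC)(OC)CCc1c(OCc2ccccc2)c(C)c(OCc2ccccc2)cc1OCc1ccccc1 | intermediate (not isolated)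
10 | methyl (2E)-3-methoxy-2-methyl-5-[2,4,6-tris(benzyloxy)-3-methylphenyl]pent-2-enoate | COC(=O)/C(C)=C(/OC)CCc1c(OCc2ccccc2)c(C)c(OCc2ccccc2)cc1OCc1ccccc1 | intermediate
11 | lithium dienolate of 10 (lithium 1,3-dimethoxy-2-methyl-5-[2,4,6-tris(benzyloxy)-3-methylphenyl]penta-1,3-dien-1-olate, geometry as in 12) | [Li+].CO/C([O-])=C(/C)\C(OC)=C\Cc1c(OCc2ccccc2)c(C)c(OCc2ccccc2)cc1OCc1ccccc1 | intermediate (not isolated)
12 | (1E,3Z)-1,3-dimethoxy-2-methyl-1-trimethylsilyloxy-5-[2,4,6-tris(benzyloxy)-3-methylphenyl]penta-1,3-diene | CO/C(O[Si](C)(C)C)=C(/C)\C(OC)=C\Cc1c(OCc2ccccc2)c(C)c(OCc2ccccc2)cc1OCc1ccccc1 | intermediate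
13 | trichloroethene | ClC=C(Cl)Cl | starting material
14 | N-methoxy-N-methylbutanamide | CCCC(=O)N(C)OC | starting material
15 | (E)-1,2-dichloro-1-(propan-2-yloxy)ethene | Cl/C=C(/Cl)OC(C)C | intermediate (not isolated)
16 | lithium (propan-2-yloxy)ethynide | [Li+].[C-]#COC(C)C | intermediate (not isolated)
17 | 1-(propan-2-yloxy)hex-1-yn-3-one | CCCC(=O)C#COC(C)C | intermediate
18 | 1-[4,6-dimethoxy-5-methyl-2-(propan-2-yloxy)-6-(trimethylsilyloxy)-3-[[2,4,6-tris(benzyloxy)-3-methylphenyl]methyl]cyclohexa-1,4-dien-1-yl]butan-1-one (mixture of diastereomers) | CCCC(=O)C1=C(OC(C)C)C(Cc2c(OCc3ccccc3)c(C)c(OCc3ccccc3)cc2OCc2ccccc2)C(OC)=C(C)C1(OC)O[Si](C)(C)C | intermediate (not isolated)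
19 | 1-[6-hydroxy-4-methoxy-5-methyl-2-(propan-2-yloxy)-3-[[2,4,6-tris(benzyloxy)-3-methylphenyl]methyl]phenyl]butan-1-one | CCCC(=O)c1c(OC(C)C)c(Cc2c(OCc3ccccc3)c(C)c(OCc3ccccc3)cc2OCc2ccccc2)c(OC)c(C)c1O | intermediate
20 | 1-[2,4,6-tris(benzyloxy)-3-[[3-butanoyl-4-hydroxy-6-methoxy-5-methyl-2-(propan-2-yloxy)phenyl]methyl]-5-methylphenyl]pentan-1-one | CCCCC(=O)c1c(OCc2ccccc2)c(C)c(OCc2ccccc2)c(Cc2c(OC(C)C)c(C(=O)CCC)c(O)c(C)c2OC)c1OCc1ccccc1 | intermediate
21 | 1-[3-[(3-butanoyl-2,4-dihydroxy-6-methoxy-5-methylphenyl)methyl]-2,4,6-trihydroxy-5-methylphenyl]pentan-1-one | CCCCC(=O)c1c(O)c(C)c(O)c(Cc2c(O)c(C(=O)CCC)c(O)c(C)c2OC)c1O | target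

Total step count: 10. Longest linear sequence: 9 steps (steps 1–6, then 8–10); step 7 is a one-step branch.

Steps most likely to fail

Step 8 (proposed new method). The donor-substituted alkyne may be too unreactive towards the hindered, fully substituted diene below the temperature at which the ynol ether fragments, or conjugate addition may occur without ring closure. The fallback uses only known chemistry and gives up the cycloaddition: the methylene bridge is made last by the phenol Mannich/ortho-quinone methide coupling of two acylphloroglucinols. It sets out from 1 and returns at 21. Friedel–Crafts acylation of 1 with pentanoyl chloride and AlCl3 in nitrobenzene should give 1-(2,4,6-trihydroxy-3-methylphenyl)pentan-1-one F1. The same reaction with butanoyl chloride should give 1-(2,4,6-trihydroxy-3-methylphenyl)butan-1-one F2. Its non-chelated para hydroxyl is methylated selectively (one equivalent of Me2SO4, K2CO3, acetone) to 1-(2,6-dihydroxy-4-methoxy-3-methylphenyl)butan-1-one F3. Aminomethylation of the single free ring carbon of F3 (CH2O, Me2NH, EtOH) gives 1-[3-[(dimethylamino)methyl]-2,6-dihydroxy-4-methoxy-5-methylphenyl]butan-1-one F4. Heating F4 with F1 in dioxane releases dimethylamine, and the ortho-quinone methide should alkylate the one free carbon of F1 to give 21.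

Step 9. The acidic acylation medium may break the diarylmethane link by ipso attack at the ring A carbon that bears the bridging CH2, strip benzyl ethers from the electron-rich ring, or acylate B4–OH. The fallback inverts the endgame, setting out from 19 and returning at 21. Deprotection of 19 (BCl3, C6HMe5, CH2Cl2, −78 → 0 °C) should give 1-[2,6-dihydroxy-4-methoxy-5-methyl-3-[(2,4,6-trihydroxy-3-methylphenyl)methyl]phenyl]butan-1-one F5. Its free phloroglucinol ring A is then acylated at its one unsubstituted carbon by a Houben–Hoesch reaction with pentanenitrile (ZnCl2, HCl gas, Et2O, 0 °C), which gives [1-[3-[(3-butanoyl-2,4-dihydroxy-6-methoxy-5-methylphenyl)methyl]-2,4,6-trihydroxy-5-methylphenyl]pentylidene]azanium chloride F6. Warm water hydrolyses F6 to 21.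

Step 10. Over-reaction of BCl3 may demethylate the hindered B6 methoxy or cleave the methylene bridge before the last ether is gone. The fallback removes the benzyl ethers without a Lewis acid, setting out from 20 and returning at 21. Hydrogenolysis of 20 (H2, Pd/C, EtOAc) should give 1-[3-[[3-butanoyl-4-hydroxy-6-methoxy-5-methyl-2-(propan-2-yloxy)phenyl]methyl]-2,4,6-trihydroxy-5-methylphenyl]pentan-1-one F7. A short exposure to a small excess of BCl3 at −78 to −20 °C (or AlCl3 in CH2Cl2 at 0 °C) then cleaves only the secondary isopropyl ether to give 21.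

Further compounds
F1 | step 8 | 1-(2,4,6-trihydroxy-3-methylphenyl)pentan-1-one | CCCCC(=O)c1c(O)cc(O)c(C)c1O
F2 | step 8 | 1-(2,4,6-trihydroxy-3-methylphenyl)butan-1-one | CCCC(=O)c1c(O)cc(O)c(C)c1O
F3 | step 8 | 1-(2,6-dihydroxy-4-methoxy-3-methylphenyl)butan-1-one | CCCC(=O)c1c(O)cc(OC)c(C)c1O
F4 | step 8 | 1-[3-[(dimethylamino)methyl]-2,6-dihydroxy-4-methoxy-5-methylphenyl]butan-1-one | CCCC(=O)c1c(O)c(CN(C)C)c(OC)c(C)c1O
F5 | step 9 | 1-[2,6-dihydroxy-4-methoxy-5-methyl-3-[(2,4,6-trihydroxy-3-methylphenyl)methyl]phenyl]butan-1-one | CCCC(=O)c1c(O)c(Cc2c(O)cc(O)c(C)c2O)c(OC)c(C)c1O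
F6 | step 9 | [1-[3-[(3-butanoyl-2,4-dihydroxy-6-methoxy-5-methylphenyl)methyl]-2,4,6-trihydroxy-5-methylphenyl]pentylidene]azanium chloride | CCCCC(=[NH2+])c1c(O)c(C)c(O)c(Cc2c(O)c(C(=O)CCC)c(O)c(C)c2OC)c1O.[Cl-]
F7 | step 10 | 1-[3-[[3-butanoyl-4-hydroxy-6-methoxy-5-methyl-2-(propan-2-yloxy)phenyl]methyl]-2,4,6-trihydroxy-5-methylphenyl]pentan-1-one | CCCCC(=O)c1c(O)c(C)c(O)c(Cc2c(OC(C)C)c(C(=O)CCC)c(O)c(C)c2OC)c1O
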